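**Strategy.** The route rests on opening ring A at C10–C11 and C21–C22. Bond C10–C21 belongs to both the cyclobutane (C9–C10–C21–C20) and ring A (C10–C11=C12–C13–C22–C21), and C13 is oxygenated, so ring A is the Diels–Alder adduct of cyclobut-2-en-1-one with a 2-silyloxy diene C11=C12(OSi)–C13=C22 built on ring B. One endo cycloaddition forms both bonds, closes ring A, sets C10, C21 and C22, and leaves a cyclobutanone (for C9 alkylation and C19–C20 closure) and a C12 silyl enol ether (for C13 hydroxylation). The diene is an enantiopure cyclohexene with a C14 dioxolane, a C17 silyl ether and a C18 benzyloxymethyl group.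

Key step: step 14

Remarks on the chemistry:
- Atom labels used for every intermediate: octyl C1–C8; carboxyl C15; cyclobutane C9–C10–C21–C20; ring A C10–C11–C12–C13–C22–C21; ring B C13–C14–C16–C17–C18–C22; ring C C18–C19–C20–C21–C22. "α-face" is the side that carries H22 (and, on ring B, the C17 oxygen and C19).
- Assumption: in step 1 the (S)-bisphosphine is taken to deliver the (2R,3R)-diol; if the sense of induction is the opposite, the (R)-ligand is used.
- Compounds 9 and 10 are mixtures of C14 epimers, which converge in step 7.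

**Part A – ring-B diene**

Step 1
Reactants: 1 3,3-diethoxypropan-1-ol; 2 4-vinyl-1,3-dioxolan-2-one (racemic)
Product: 3 (2R,3R)-5,5-diethoxy-2-vinylpentane-1,3-diol
Conditions: [Ir(cod)Cl]2 (cat.), (S)-SEGPHOS, 4-cyano-3-nitrobenzoic acid (cat.), K3PO4 (cat.), THF, 90 °C
Reagents that add atoms: none
Why: Iridium-catalysed transfer-hydrogenative carbonyl (hydroxymethyl)allylation: the catalyst dehydrogenates 1 to its aldehyde, ionises 2 with loss of CO2 to an (E)-σ-allyl iridium species, and a closed chair transition state under control of the chiral bisphosphine should give the anti diol, setting C17 and C18 together.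

Step 2
Reactants: 3 (2R,3R)-5,5-diethoxy-2-vinylpentane-1,3-diol
Product: 5 (3R,4R)-4-[(benzyloxy)methyl]-1,1-diethoxyhex-5-en-3-ol, via dibutylstannylene acetal 4 (not isolated)
Conditions: Bu2SnO, toluene, reflux (–H2O); then BnBr, Bu4NI (cat.), 80 °C
Reagents that add atoms: benzyl bromide, BrCc1ccccc1
Why: Stannylene-acetal-directed O-alkylation: the six-membered stannylene activates the less hindered primary oxygen (C19–O), which should be benzylated selectively while the C17 hydroxyl stays free.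

Step 3
Reactants: 5 (3R,4R)-4-[(benzyloxy)methyl]-1,1-diethoxyhex-5-en-3-ol
Product: 6 tert-butyl{[(3R,4R)-4-[(benzyloxy)methyl]-1,1-diethoxyhex-5-en-3-yl]oxy}dimethylsilane
Conditions: TBSCl, imidazole, DMF, 23 °C
Reagents that add atoms: tert-butyldimethylsilyl chloride, CC(C)(C)[Si](C)(C)Cl
Why: Imidazole-promoted silylation of the secondary C17 alcohol under base, which leaves the diethyl acetal intact; no stereocentre is touched.

Step 4
Reactants: 6 tert-butyl{[(3R,4R)-4-[(benzyloxy)methyl]-1,1-diethoxyhex-5-en-3-yl]oxy}dimethylsilane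
Product: 7 (3R,4R)-4-[(benzyloxy)methyl]-3-[(tert-butyldimethylsilyl)oxy]hex-5-enal
Conditions: PPTS (cat.), acetone/H2O (10:1), 50 °C
Reagents that add atoms: water, O
Why: Mild acid-catalysed acetal hydrolysis that the secondary TBS ether, the benzyl ether and the terminal alkene should tolerate.

Step 5
Reactants: 7 (3R,4R)-4-[(benzyloxy)methyl]-3-[(tert-butyldimethylsilyl)oxy]hex-5-enal; 8 vinylmagnesium bromide
Product: 9 (5R,6R)-6-[(benzyloxy)methyl]-5-[(tert-butyldimethylsilyl)oxy]octa-1,7-dien-3-ol (both C3 epimers)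
Conditions: THF, –78 °C; aq. NH4Cl
Reagents that add atoms: none
Why: Grignard 1,2-addition to the aldehyde; both C14 epimers are carried on because C14 becomes a carbonyl in step 7.

Step 6
Reactants: 9 (5R,6R)-6-[(benzyloxy)methyl]-5-[(tert-butyldimethylsilyl)oxy]octa-1,7-dien-3-ol
Product: 10 (4R,5R)-4-[(benzyloxy)methyl]-5-[(tert-butyldimethylsilyl)oxy]cyclohex-2-en-1-ol (both C1 epimers)
Conditions: second-generation Grubbs catalyst (cat.), CH2Cl2 (dilute), 40 °C
Reagents that add atoms: none
Why: Ring-closing olefin metathesis of two monosubstituted alkenes closes six-membered ring B with the C13=C22 double bond and releases ethene.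

Step 7
Reactants: 10 (4R,5R)-4-[(benzyloxy)methyl]-5-[(tert-butyldimethylsilyl)oxy]cyclohex-2-en-1-ol
Product: 11 (4R,5R)-4-[(benzyloxy)methyl]-5-[(tert-butyldimethylsilyl)oxy]cyclohex-2-en-1-one
Conditions: MnO2, CH2Cl2, 23 °C
Reagents that add atoms: none
Why: Selective allylic-alcohol oxidation by MnO2 gives the cis-4,5-disubstituted enone and merges the C14 epimers.

Step 8
Reactants: 11 (4R,5R)-4-[(benzyloxy)methyl]-5-[(tert-butyldimethylsilyl)oxy]cyclohex-2-en-1-one
Product: 12 (4R,5R)-4-[(benzyloxy)methyl]-5-[(tert-butyldimethylsilyl)oxy]-2-iodocyclohex-2-en-1-one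
Conditions: I2, pyridine, CH2Cl2, 0 → 23 °C
Reagents that add atoms: iodine, II
Why: Pyridine-mediated α-iodination of an enone (Baylis–Hillman-type conjugate addition, iodination of the enolate, elimination) places iodine at C13.

Step 9
Reactants: 12 (4R,5R)-4-[(benzyloxy)methyl]-5-[(tert-butyldimethylsilyl)oxy]-2-iodocyclohex-2-en-1-one
Product: 13 tert-butyl{[(8R,9R)-8-[(benzyloxy)methyl]-6-iodo-1,4-dioxaspiro[4.5]dec-6-en-9-yl]oxy}dimethylsilane
Conditions: Me3SiOCH2CH2OSiMe3, TMSOTf (cat.), CH2Cl2, –78 → –20 °C; pyridine quench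
Reagents that add atoms: 1,2-bis(trimethylsilyloxy)ethane, C[Si](C)(C)OCCO[Si](C)(C)C
Why: Silyl-triflate-catalysed ketalisation with the bis-silyl glycol at low temperature; α-halo enones are ketalised without migration of the double bond, and the silyl and benzyl ethers should survive.

Step 10
Reactants: 13 tert-butyl{[(8R,9R)-8-[(benzyloxy)methyl]-6-iodo-1,4-dioxaspiro[4.5]dec-6-en-9-yl]oxy}dimethylsilane; 14 N-methoxy-N-methylacetamide
Product: 16 1-[(8R,9R)-8-[(benzyloxy)methyl]-9-[(tert-butyldimethylsilyl)oxy]-1,4-dioxaspiro[4.5]dec-6-en-6-yl]ethan-1-one, via C13 vinyllithium 15 (not isolated)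
Conditions: t-BuLi (2.1 equiv), Et2O, –78 °C; then 14, –78 → 0 °C; aq. NH4Cl
Reagents that add atoms: none
Why: Iodine–lithium exchange gives the vinyllithium (a masked α-keto vinyl anion), which is acylated once in a Weinreb ketone synthesis through the stable chelated tetrahedral adduct.

Step 11
Reactants: 16 1-[(8R,9R)-8-[(benzyloxy)methyl]-9-[(tert-butyldimethylsilyl)oxy]-1,4-dioxaspiro[4.5]dec-6-en-6-yl]ethan-1-one
Product: 18 (8R,9R)-8-[(benzyloxy)methyl]-9-[(tert-butyldimethylsilyl)oxy]-6-{1-[(tert-butyldimethylsilyl)oxy]ethenyl}-1,4-dioxaspiro[4.5]dec-6-ene, via lithium dienolate 17 (not isolated)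
Conditions: LiN(iPr)2 (LDA), THF, –78 °C; TBSOTf, –78 °C; Et3N quench
Reagents that add atoms: tert-butyldimethylsilyl trifluoromethanesulfonate, CC(C)(C)[Si](C)(C)OS(=O)(=O)C(F)(F)F
Why: Kinetic deprotonation of the methyl group (α′ to the enone) and O-silylation should give the 2-silyloxy diene C11=C12(OTBS)–C13=C22 without touching the ring stereocentres.

**Part B – dienophile**

Step 12
Reactants: 19 3-oxocyclobutane-1-carboxylic acid
Product: 20 3-bromocyclobutan-1-one
Conditions: HgO, Br2, MgSO4, CH2Cl2, reflux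
Reagents that add atoms: bromine, BrBr
Why: HgO-modified Hunsdiecker bromodecarboxylation (acyl hypobromite, radical decarboxylation, bromine transfer).

Step 13
Reactants: 20 3-bromocyclobutan-1-one
Product: 21 cyclobut-2-en-1-one
Conditions: Bu3N, 23 °C; distilled under reduced pressure into a cold trap, used at once
Reagents that add atoms: none
Why: Amine-induced E1cB dehydrobromination of the β-bromo ketone gives the strained enone.

**Part C – key step**

Step 14
Reactants: 18 (8R,9R)-8-[(benzyloxy)methyl]-9-[(tert-butyldimethylsilyl)oxy]-6-{1-[(tert-butyldimethylsilyl)oxy]ethenyl}-1,4-dioxaspiro[4.5]dec-6-ene; 21 cyclobut-2-en-1-one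
Product: 22 endo cycloadduct: tricyclic C20 cyclobutanone with C12(OTBS)=C13 enol ether (C14 dioxolane; 17-OTBS; 18-CH2OBn; H10, H21, H22 cis; H18 trans to H22)
Conditions: 21 (3 equiv), toluene, 23 → 45 °C, BHT (trace)
Reagents that add atoms: none
Why: Concerted, asynchronous normal-demand [4+2] cycloaddition in which the enol-ether terminus C11 of the s-cis diene bonds to the β-carbon C10 of the strained enone and C22 bonds to the α-carbon C21, the double bond moving to C12=C13. The closest known reaction type is the thermal Diels–Alder reaction of cyclobut-2-en-1-one with 2-silyloxy dienes, for which this dienophile is reactive without Lewis acid and strongly endo-selective. Ring A (C10–C11–C12–C13–C22–C21) closes as a six-membered ring by intermolecular cycloaddition across the diene termini and is cis-fused to the four-membered ring. C22 is controlled by the diene face: the C17 OTBS and C18 CH2OBn groups both lie on the α-face, so the dienophile should add to the β-face and C21 ends trans to C19. C21 and C10 are controlled relative to C22 by the endo transition state (carbonyl C20 under the diene), which places the cyclobutanone cis to C18 as the later C19–C20 closure requires, and by suprafacial addition, which keeps H10 and H21 cis. The regiochemistry follows from the 2-silyloxy and C22-alkyl substituents polarising the diene in the same sense, and the dioxolane keeps C14 out of conjugation so that the diene stays electron-rich.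

**Part D – from the cycloadduct to the target**

Step 15
Reactants: 22 endo cycloadduct; 23 1-bromooct-2-yne
Product: 25 C9-(oct-2-yn-1-yl) cyclobutanone (side chain trans to C11), via C9 lithium enolate 24 (not isolated)
Conditions: LiN(iPr)2 (LDA), THF, –78 °C; then 23, –78 → –30 °C
Reagents that add atoms: none
Why: Kinetic enolate alkylation: the base removes a C9 proton and not the ring-fusion C21–H, and the reactive propargylic bromide should attack the convex face of the enolate, trans to C11, which sets C9.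

Step 16
Reactants: 25 C9-(oct-2-yn-1-yl) cyclobutanone
Product: 26 C9-octyl C19-hydroxy cyclobutanone
Conditions: H2 (1 atm), Pd(OH)2/C, EtOAc, 23 °C
Reagents that add atoms: none
Why: Heterogeneous hydrogenation saturates the alkyne to the octyl chain and hydrogenolyses the benzyl ether in one operation, while the tetrasubstituted silyl enol ether and the ketone should be inert; 26 may rest as its C19–O–C20 hemiketal.

Step 17
Reactants: 26 C9-octyl C19-hydroxy cyclobutanone
Product: 28 C9-octyl C19-iodo cyclobutanone, via C19 mesylate 27 (not isolated)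
Conditions: MsCl, Et3N, CH2Cl2, 0 °C; then NaI, butan-2-one, 60 °C
Reagents that add atoms: sodium iodide, [Na+].[I-]
Why: Sulfonylation of the primary alcohol (drawn from the open form of the hemiketal equilibrium) and Finkelstein displacement; the absence of electrophilic iodine spares the silyl enol ether.

Step 18
Reactants: 28 C9-octyl C19-iodo cyclobutanone
Product: 29 tetracyclic C20 tertiary cyclobutanol (ring C closed by C19–C20; C12 TBS enol ether)
Conditions: SmI2 (2.5 equiv), HMPA, THF, –78 → 0 °C; aq. NH4Cl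
Reagents that add atoms: none
Why: Intramolecular samarium Barbier reaction: reduction of the C–I bond and addition of C19 to the strained C20 ketone closes five-membered ring C, and the tether allows attack only on the face cis to C22, so the cis-fused cyclobutanol should result.

Step 19
Reactants: 29 tetracyclic C20 tertiary cyclobutanol
Product: 31 C20 methyl oxalate, via potassium alkoxide 30 (not isolated)
Conditions: KN(SiMe3)2, THF, –78 °C; ClCOCO2Me, –78 → 0 °C
Reagents that add atoms: methyl chlorooxoacetate, COC(=O)C(=O)Cl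
Why: Acylation of the pre-formed potassium alkoxide of the hindered tertiary alcohol by the reactive oxalyl half-ester chloride.

Step 20
Reactants: 31 C20 methyl oxalate
Product: 32 C20-deoxy tetracycle (C20–H; C12 TBS enol ether; C14 dioxolane; 17-OTBS)
Conditions: Bu3SnH, AIBN, toluene, 110 °C
Reagents that add atoms: none
Why: Barton–McCombie-type radical deoxygenation of a tertiary methyl oxalate gives the tertiary C20 radical, which should take hydrogen on the exo face because ring C and the cyclobutane can only be cis-fused.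

Step 21
Reactants: 32 C20-deoxy tetracycle
Product: 34 C12 ketone with 13-OTBS on the α-face, via silyloxy epoxide 33 (not isolated)
Conditions: dimethyldioxirane, acetone/CH2Cl2, –40 → 0 °C; then 40 °C
Reagents that add atoms: dimethyldioxirane, CC1(C)OO1
Why: Rubottom oxidation: the dioxirane should epoxidise the electron-rich C12=C13 enol ether on the convex α-face (cis to H22, away from the cyclobutane and ring C), and 1,4-silyl migration in the silyloxy oxirane gives the ketone with the new C13 oxygen already protected.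

Step 22
Reactants: 34 C12 ketone with 13-OTBS
Product: 36 C12 enol triflate (C11=C12), via C11 potassium enolate 35 (not isolated)
Conditions: KN(SiMe3)2, THF, –78 °C; PhNTf2, –78 → 0 °C
Reagents that add atoms: N-phenylbis(trifluoromethanesulfonimide), O=S(=O)(N(c1ccccc1)S(=O)(=O)C(F)(F)F)C(F)(F)F
Why: Enolisation can occur only towards C11 because C13 is quaternary, and O-sulfonylation gives the enol triflate.

Step 23
Reactants: 36 C12 enol triflate
Product: 37 C11=C12 alkene (13-OTBS; C14 dioxolane; 17-OTBS)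
Conditions: Pd(OAc)2 (cat.), PPh3, Bu3N, HCO2H, DMF, 60 °C
Reagents that add atoms: none
Why: Palladium-catalysed formate reduction of the enol triflate (oxidative addition to zerovalent palladium, formate exchange, decarboxylation, reductive elimination) leaves the C11=C12 alkene.

Step 24
Reactants: 37 C11=C12 alkene
Product: 38 C14 ketone
Conditions: PPTS, acetone/H2O (9:1), 60 °C
Reagents that add atoms: water, O
Why: Acid-catalysed ketal hydrolysis frees the C14 ketone under conditions mild enough for the secondary and tertiary TBS ethers.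

Step 25
Reactants: 38 C14 ketone
Product: 40 C14 enol triflate (C14=C16), via C16 potassium enolate 39 (not isolated)
Conditions: KN(SiMe3)2, N-(5-chloropyridin-2-yl)bis(trifluoromethanesulfonimide), THF, –78 °C
Reagents that add atoms: N-(5-chloropyridin-2-yl)bis(trifluoromethanesulfonimide), O=S(=O)(N(c1ccc(Cl)cn1)S(=O)(=O)C(F)(F)F)C(F)(F)F
Why: Only C16 carries α-hydrogens, so the enolate forms towards C16 and is trapped at –78 °C, faster than β-elimination of the C17 silyloxy group, as the enol triflate.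

Step 26
Reactants: 40 C14 enol triflate; 41 carbon monoxide
Product: 42 2-(trimethylsilyl)ethyl ester of the bis-TBS-protected target
Conditions: Pd(OAc)2 (cat.), 1,3-bis(diphenylphosphino)propane, CO (1 atm), Me3SiCH2CH2OH, Et3N, DMF, 60 °C
Reagents that add atoms: 2-(trimethylsilyl)ethanol, C[Si](C)(C)CCO
Why: Palladium-catalysed alkoxycarbonylation of the enol triflate (oxidative addition, CO insertion, alcoholysis of the acyl palladium) installs C15 on C14 with the C14=C16 double bond in place.

Step 27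
Reactants: 42 2-(trimethylsilyl)ethyl ester of the bis-TBS-protected target
Product: 43 target acid CNP0106718.3
Conditions: Bu4NF (excess), THF, 23 → 50 °C; pH 5 buffer
Reagents that add atoms: none
Why: Fluoride cleaves both TBS ethers and, by β-elimination of the silylethyl group, the ester, under non-acidic conditions that the doubly allylic tertiary alcohol should tolerate; all eight stereocentres are already in place.

**Compound list**

1 | 3,3-diethoxypropan-1-ol | CCOC(OCC)CCO | starting material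
2 | 4-vinyl-1,3-dioxolan-2-one (racemic) | C=CC1COC(=O)O1 | starting material
3 | (2R,3R)-5,5-diethoxy-2-vinylpentane-1,3-diol | CCOC(OCC)C[C@@H](O)[C@@H](CO)C=C | intermediate
4 | dibutylstannylene acetal of 3 (2,2-dibutyl-1,3,2-dioxastanninane) | CCOC(OCC)C[C@@H](O[Sn]1(CCCC)CCCC)[C@@H](CO1)C=C | intermediate
5 | (3R,4R)-4-[(benzyloxy)methyl]-1,1-diethoxyhex-5-en-3-ol | CCOC(OCC)C[C@@H](O)[C@@H](COCc1ccccc1)C=C | intermediate
6 | tert-butyl{[(3R,4R)-4-[(benzyloxy)methyl]-1,1-diethoxyhex-5-en-3-yl]oxy}dimethylsilane | CCOC(OCC)C[C@@H](O[Si](C)(C)C(C)(C)C)[C@@H](COCc1ccccc1)C=C | intermediate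
7 | (3R,4R)-4-[(benzyloxy)methyl]-3-[(tert-butyldimethylsilyl)oxy]hex-5-enal | O=CC[C@@H](O[Si](C)(C)C(C)(C)C)[C@@H](COCc1ccccc1)C=C | intermediate
8 | vinylmagnesium bromide | C=C[Mg]Br | starting material
9 | (5R,6R)-6-[(benzyloxy)methyl]-5-[(tert-butyldimethylsilyl)oxy]octa-1,7-dien-3-ol (C3 epimers) | C=CC(O)C[C@@H](O[Si](C)(C)C(C)(C)C)[C@@H](COCc1ccccc1)C=C | intermediate
10 | (4R,5R)-4-[(benzyloxy)methyl]-5-[(tert-butyldimethylsilyl)oxy]cyclohex-2-en-1-ol (C1 epimers) | OC1C=C[C@H](COCc2ccccc2)[C@H](O[Si](C)(C)C(C)(C)C)C1 | intermediate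
11 | (4R,5R)-4-[(benzyloxy)methyl]-5-[(tert-butyldimethylsilyl)oxy]cyclohex-2-en-1-one | O=C1C=C[C@H](COCc2ccccc2)[C@H](O[Si](C)(C)C(C)(C)C)C1 | intermediate
12 | (4R,5R)-4-[(benzyloxy)methyl]-5-[(tert-butyldimethylsilyl)oxy]-2-iodocyclohex-2-en-1-one | O=C1C(I)=C[C@H](COCc2ccccc2)[C@H](O[Si](C)(C)C(C)(C)C)C1 | intermediate
13 | tert-butyl{[(8R,9R)-8-[(benzyloxy)methyl]-6-iodo-1,4-dioxaspiro[4.5]dec-6-en-9-yl]oxy}dimethylsilane | IC1=C[C@H](COCc2ccccc2)[C@H](O[Si](C)(C)C(C)(C)C)CC13OCCO3 | intermediate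
14 | N-methoxy-N-methylacetamide | CON(C)C(C)=O | starting material
15 | C13 vinyllithium from 13 | [Li]C1=C[C@H](COCc2ccccc2)[C@H](O[Si](C)(C)C(C)(C)C)CC13OCCO3 | intermediate
16 | 1-[(8R,9R)-8-[(benzyloxy)methyl]-9-[(tert-butyldimethylsilyl)oxy]-1,4-dioxaspiro[4.5]dec-6-en-6-yl]ethan-1-one | CC(=O)C1=C[C@H](COCc2ccccc2)[C@H](O[Si](C)(C)C(C)(C)C)CC13OCCO3 | intermediate
17 | lithium dienolate of 16 | C=C(O[Li])C1=C[C@H](COCc2ccccc2)[C@H](O[Si](C)(C)C(C)(C)C)CC13OCCO3 | intermediate
18 | (8R,9R)-8-[(benzyloxy)methyl]-9-[(tert-butyldimethylsilyl)oxy]-6-{1-[(tert-butyldimethylsilyl)oxy]ethenyl}-1,4-dioxaspiro[4.5]dec-6-ene (ring-B 2-silyloxy diene) | C=C(O[Si](C)(C)C(C)(C)C)C1=C[C@H](COCc2ccccc2)[C@H](O[Si](C)(C)C(C)(C)C)CC13OCCO3 | intermediate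
19 | 3-oxocyclobutane-1-carboxylic acid | O=C1CC(C1)C(=O)O | starting material
20 | 3-bromocyclobutan-1-one | O=C1CC(Br)C1 | intermediate
21 | cyclobut-2-en-1-one | O=C1C=CC1 | intermediate
22 | endo cycloadduct: cyclobutanone (C20=O, C9H2) cis-fused at C10–C21 to ring A with C12(OTBS)=C13, ring B with C14 dioxolane, 17-OTBS, 18-CH2OBn; H10, H21, H22 cis; H18 trans to H22; 17-O cis to C19 | C1[C@@H]2CC(O[Si](C)(C)C(C)(C)C)=C3C4(OCCO4)C[C@@H](O[Si](C)(C)C(C)(C)C)[C@@H](COCc5ccccc5)[C@@H]3[C@@H]2C1=O | intermediate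
23 | 1-bromooct-2-yne | CCCCCC#CCBr | starting material
24 | C9 lithium enolate of 22 (C9=C20) | [Li]OC1=C[C@@H]2CC(O[Si](C)(C)C(C)(C)C)=C3C4(OCCO4)C[C@@H](O[Si](C)(C)C(C)(C)C)[C@@H](COCc5ccccc5)[C@@H]3[C@H]12 | intermediate
25 | C9-(oct-2-yn-1-yl) cyclobutanone, side chain trans to C11 | CCCCCC#CC[C@H]1[C@@H]2CC(O[Si](C)(C)C(C)(C)C)=C3C4(OCCO4)C[C@@H](O[Si](C)(C)C(C)(C)C)[C@@H](COCc5ccccc5)[C@@H]3[C@@H]2C1=O | intermediate
26 | C9-octyl C19-hydroxy cyclobutanone | CCCCCCCC[C@H]1[C@@H]2CC(O[Si](C)(C)C(C)(C)C)=C3C4(OCCO4)C[C@@H](O[Si](C)(C)C(C)(C)C)[C@@H](CO)[C@@H]3[C@@H]2C1=O | intermediate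
27 | C19 mesylate of 26 | CCCCCCCC[C@H]1[C@@H]2CC(O[Si](C)(C)C(C)(C)C)=C3C4(OCCO4)C[C@@H](O[Si](C)(C)C(C)(C)C)[C@@H](COS(C)(=O)=O)[C@@H]3[C@@H]2C1=O | intermediate
28 | C9-octyl C19-iodo cyclobutanone | CCCCCCCC[C@H]1[C@@H]2CC(O[Si](C)(C)C(C)(C)C)=C3C4(OCCO4)C[C@@H](O[Si](C)(C)C(C)(C)C)[C@@H](CI)[C@@H]3[C@@H]2C1=O | intermediate
29 | tetracyclic C20 tertiary cyclobutanol (C19–C20 bond; 20-OH exo; ring C cis-fused to cyclobutane and ring A, trans-fused to ring B) | CCCCCCCC[C@H]1[C@@H]2CC(O[Si](C)(C)C(C)(C)C)=C3C5(OCCO5)C[C@@H](O[Si](C)(C)C(C)(C)C)[C@H]4C[C@@]1(O)[C@H]2[C@@H]43 | intermediate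
30 | potassium alkoxide of 29 | CCCCCCCC[C@H]1[C@@H]2CC(O[Si](C)(C)C(C)(C)C)=C3C5(OCCO5)C[C@@H](O[Si](C)(C)C(C)(C)C)[C@H]4C[C@@]1(O[K])[C@H]2[C@@H]43 | intermediate
31 | C20 methyl oxalate of 29 | CCCCCCCC[C@H]1[C@@H]2CC(O[Si](C)(C)C(C)(C)C)=C3C5(OCCO5)C[C@@H](O[Si](C)(C)C(C)(C)C)[C@H]4C[C@@]1(OC(=O)C(=O)OC)[C@H]2[C@@H]43 | intermediate
32 | C20-deoxy tetracycle (H10, H20, H21, H22 cis; C12 TBS enol ether) | CCCCCCCC[C@H]1[C@@H]2CC(O[Si](C)(C)C(C)(C)C)=C3C5(OCCO5)C[C@@H](O[Si](C)(C)C(C)(C)C)[C@H]4C[C@H]1[C@H]2[C@@H]43 | intermediate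
33 | C12,C13 α-face silyloxy epoxide of 32 | CCCCCCCC[C@H]1[C@@H]2C[C@@]6(O[Si](C)(C)C(C)(C)C)O[C@]63C5(OCCO5)C[C@@H](O[Si](C)(C)C(C)(C)C)[C@H]4C[C@H]1[C@H]2[C@@H]43 | intermediate
34 | C12 ketone with 13-OTBS (13-O cis to H22) | CCCCCCCC[C@H]1[C@@H]2CC(=O)[C@]3(O[Si](C)(C)C(C)(C)C)C5(OCCO5)C[C@@H](O[Si](C)(C)C(C)(C)C)[C@H]4C[C@H]1[C@H]2[C@@H]43 | intermediate
35 | C11 potassium enolate of 34 | CCCCCCCC[C@H]1[C@@H]2C=C(O[K])[C@]3(O[Si](C)(C)C(C)(C)C)C5(OCCO5)C[C@@H](O[Si](C)(C)C(C)(C)C)[C@H]4C[C@H]1[C@H]2[C@@H]43 | intermediate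
36 | C12 enol triflate (C11=C12) | CCCCCCCC[C@H]1[C@@H]2C=C(OS(=O)(=O)C(F)(F)F)[C@]3(O[Si](C)(C)C(C)(C)C)C5(OCCO5)C[C@@H](O[Si](C)(C)C(C)(C)C)[C@H]4C[C@H]1[C@H]2[C@@H]43 | intermediate
37 | C11=C12 alkene (13-OTBS; C14 dioxolane; 17-OTBS) | CCCCCCCC[C@H]1[C@@H]2C=C[C@]3(O[Si](C)(C)C(C)(C)C)C5(OCCO5)C[C@@H](O[Si](C)(C)C(C)(C)C)[C@H]4C[C@H]1[C@H]2[C@@H]43 | intermediate
38 | C14 ketone | CCCCCCCC[C@H]1[C@@H]2C=C[C@]3(O[Si](C)(C)C(C)(C)C)C(=O)C[C@@H](O[Si](C)(C)C(C)(C)C)[C@H]4C[C@H]1[C@H]2[C@@H]43 | intermediate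
39 | C16 potassium enolate of 38 | CCCCCCCC[C@H]1[C@@H]2C=C[C@]3(O[Si](C)(C)C(C)(C)C)C(O[K])=C[C@@H](O[Si](C)(C)C(C)(C)C)[C@H]4C[C@H]1[C@H]2[C@@H]43 | intermediate
40 | C14 enol triflate (C14=C16) | CCCCCCCC[C@H]1[C@@H]2C=C[C@]3(O[Si](C)(C)C(C)(C)C)C(OS(=O)(=O)C(F)(F)F)=C[C@@H](O[Si](C)(C)C(C)(C)C)[C@H]4C[C@H]1[C@H]2[C@@H]43 | intermediate
41 | carbon monoxide | [C-]#[O+] | starting material
42 | 2-(trimethylsilyl)ethyl ester of the 13,17-bis-TBS-protected target | CCCCCCCC[C@H]1[C@@H]2C=C[C@]3(O[Si](C)(C)C(C)(C)C)C(C(=O)OCC[Si](C)(C)C)=C[C@@H](O[Si](C)(C)C(C)(C)C)[C@H]4C[C@H]1[C@H]2[C@@H]43 | intermediate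
43 | target acid CNP0106718.3: 9-octyl-13,17-dihydroxy tetracycle with C11=C12 and C14=C16, C14 carboxylic acid; (9R,10S,13R,17S,18S,20R,21R,22S) in the atom labels used here | CCCCCCCC[C@H]1[C@@H]2C=C[C@]3(O)C(C(=O)O)=C[C@@H](O)[C@H]4C[C@H]1[C@H]2[C@@H]43 | target

**Count and risk**

Total steps: 27. Longest linear sequence: 25 (steps 1–11 and 14–27); steps 12–13 are the branch to the dienophile.

Steps most likely to fail:

1. Step 14. The hindered diene may react so slowly that oligomerisation of the dienophile and hydrolysis of the dienol ether compete, and the C14 dioxolane may erode the endo preference. The fallback sets out from 21 and 18 and returns at 22. Compound 21 would be brominated (Br2, CH2Cl2, –78 °C) to 2,3-dibromocyclobutan-1-one F1 and dehydrobrominated with Et3N to 2-bromocyclobut-2-en-1-one F2, a markedly more electrophilic dienophile. Cycloaddition of F2 with 18 should give the C21-bromo cycloadduct F3 in the same regio- and endo sense. Radical debromination (Bu3SnH, AIBN, benzene, 80 °C) would then give 22, since the ring-fusion radical can only accept hydrogen to re-form the cis-fused cyclobutanone.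

2. Step 18. Electron transfer to the strained ketone may outrun reduction of the iodide, leading to simple carbonyl reduction or pinacol coupling instead of ring closure. The fallback sets out from 28 and returns at 32, making steps 19 and 20 unnecessary. Compound 28 would be condensed with 1-amino-2-phenylaziridine to the N-aziridinyl imine F4. Treatment with Bu3SnH/AIBN (benzene, 80 °C) generates the C19 radical, which adds 5-exo to the C20 imine carbon; the aminyl radical expels styrene and dinitrogen, and the resulting C20 radical takes hydrogen to give 32.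

3. Step 20. The tertiary oxalate may eliminate thermally, or the C20 radical may open the four-membered ring before hydrogen transfer at 110 °C. The fallback sets out from 29 and returns at 32. Compound 29 would be converted (KN(SiMe3)2; 4-methylbenzoyl chloride) into the C20 4-methylbenzoate F5. Single-electron reduction with SmI2/HMPA in THF at 23 °C fragments the ester radical anion, and the C20 radical is reduced and protonated at room temperature without a tin hydride chain, giving 32.

**Further compounds**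

F1 | step 14 | 2,3-dibromocyclobutan-1-one | O=C1CC(Br)C1Br
F2 | step 14 | 2-bromocyclobut-2-en-1-one | O=C1CC=C1Br
F3 | step 14 | C21-bromo endo cycloadduct | C1[C@@H]2CC(O[Si](C)(C)C(C)(C)C)=C3C4(OCCO4)C[C@@H](O[Si](C)(C)C(C)(C)C)[C@@H](COCc5ccccc5)[C@@H]3[C@]2(Br)C1=O
F4 | step 18 | N-(2-phenylaziridin-1-yl) imine of 28 | CCCCCCCC[C@H]1[C@@H]2CC(O[Si](C)(C)C(C)(C)C)=C3C4(OCCO4)C[C@@H](O[Si](C)(C)C(C)(C)C)[C@@H](CI)[C@@H]3[C@@H]2C1=NN6CC6c7ccccc7
F5 | step 20 | C20 4-methylbenzoate of 29 | CCCCCCCC[C@H]1[C@@H]2CC(O[Si](C)(C)C(C)(C)C)=C3C5(OCCO5)C[C@@H](O[Si](C)(C)C(C)(C)C)[C@H]4C[C@@]1(OC(=O)c6ccc(C)cc6)[C@H]2[C@@H]43
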